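The depsidone is disconnected at the diaryl ether C–O bond to a depside. In ring B the ether carbon (C-4 of the phthalide) is the only C–H; it lies para to the free C-7 phenol and next to the ester-bearing C-5. Two-electron oxidation of that phenol makes C-4 electrophilic, and the ring A 2-hydroxyl, positioned by the ester linkage, closes the seven-membered dioxepinone in one operation. The precursor is the depside of the acetoxymethyl phthalide, lactol masked as methyl acetal, with a haematommic acid whose 4-hydroxyl is a tert-butyl carbonate, so that ring B, not ring A, is the ring oxidised. The labile lactol centre is fixed last by crystallisation.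

Key step: step 10

Assumption: the lactol carbon interconverts in solution through the ring-opened 2-formylbenzoic acid, so all acetal intermediates are carried as racemates (a defined acetal configuration would be lost on hydrolysis anyway). The (S) configuration can therefore be fixed only in the crystal at step 12, which presupposes that galbinic acid forms enantiomorphic crystals and that (S) seed crystals are secured once by enantioselective chromatography.

Remark on precursor design: ring A with a free 4-hydroxyl is a resorcinol with an open position (C-5) para to a hydroxyl and would be oxidised before ring B; it is therefore carried as the 4-O-tert-butyl carbonate.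

Locants: phthalide = isobenzofuran-1(3H)-one (C-1 lactone carbonyl, C-3 acetal carbon, C-4 to C-7 arene carbons); ring A is numbered as a benzoate (C-1 carboxyl, 2-OH, 3-CHO, 4-O, 6-CH3).

Step 1
Reactants: 1 atraric acid (methyl 2,4-dihydroxy-3,6-dimethylbenzoate)
Product: 2 methyl 3,6-dimethyl-2,4-bis[(2,2,2-trichloroethoxy)carbonyloxy]benzoate
Conditions: Cl3CCH2OCOCl (2.4 equiv), pyridine, DMAP (cat.), CH2Cl2, 0 °C to rt
Reagents that add atoms: 2,2,2-trichloroethyl chloroformate, ClC(=O)OCC(Cl)(Cl)Cl
Why: DMAP-catalysed O-acylation of both phenols with a chloroformate gives electron-withdrawing carbonates that should suppress nuclear bromination in step 2 and can later be removed under non-basic reductive conditions.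

Step 2
Reactants: 2 methyl 3,6-dimethyl-2,4-bis[(2,2,2-trichloroethoxy)carbonyloxy]benzoate
Product: 3 methyl 3-(bromomethyl)-6-(dibromomethyl)-2,4-bis[(2,2,2-trichloroethoxy)carbonyloxy]benzoate
Conditions: NBS (3.3 equiv), AIBN (cat.), PhCF3, 85 °C, visible light
Reagents that add atoms: N-bromosuccinimide, BrN1C(=O)CCC1=O
Why: Wohl–Ziegler radical benzylic bromination should take the 6-methyl group (one ortho substituent) to the gem-dibromide, while the 3-methyl group, flanked by two carbonates that hinder a planar α-bromobenzyl radical, should stop at the monobromide.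

Step 3
Reactants: 3 methyl 3-(bromomethyl)-6-(dibromomethyl)-2,4-bis[(2,2,2-trichloroethoxy)carbonyloxy]benzoate
Product: 5 racemic 6-(acetoxymethyl)-3-methoxy-5,7-bis[(2,2,2-trichloroethoxy)carbonyloxy]phthalide, via 3-acetoxyphthalide 4 (not isolated)
Conditions: AgOAc (3.5 equiv), AcOH, 70 °C, dark; filter, concentrate; then MeOH, TsOH·H2O (cat.), rt
Reagents that add atoms: silver acetate, CC(=O)[O-].[Ag+]; methanol, CO
Why: Silver-assisted solvolysis turns the primary bromide into the acetate and ionises the gem-dibromide, whose cation is captured by the neighbouring ester carbonyl (lactonisation with loss of the ester methyl as methyl acetate) to give the acylal, and acid-catalysed acylal-to-acetal exchange through the phthalidyl oxocarbenium ion then installs the methoxy group; the new C-3 centre forms as the racemate and needs no control.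

Step 4
Reactants: 5 racemic 6-(acetoxymethyl)-3-methoxy-5,7-bis[(2,2,2-trichloroethoxy)carbonyloxy]phthalide
Product: 6 racemic 6-(acetoxymethyl)-5,7-dihydroxy-3-methoxyphthalide
Conditions: Zn dust, AcOH–THF (1:1), 0 °C to rt
Reagents that add atoms: none
Why: Zinc-mediated reductive β-elimination of the 2,2,2-trichloroethyl carbonates frees both phenols without base, so the ortho-hydroxybenzyl acetate is not driven to a quinone methide, and any acetate exchange in AcOH is degenerate.

Step 5
Reactants: 7 orsellinic acid (2,4-dihydroxy-6-methylbenzoic acid)
Product: 8 benzyl orsellinate (benzyl 2,4-dihydroxy-6-methylbenzoate)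
Conditions: BnBr, KHCO3, DMF, rt
Reagents that add atoms: benzyl bromide, BrCc1ccccc1
Why: SN2 O-alkylation of the carboxylate, which KHCO3 forms selectively because the phenols are much weaker acids.

Step 6
Reactants: 8 benzyl orsellinate
Product: 9 benzyl haematommate (benzyl 3-formyl-2,4-dihydroxy-6-methylbenzoate)
Conditions: Cl2CHOCH3, TiCl4, CH2Cl2, −78 to 0 °C; then aq. HCl
Reagents that add atoms: dichloromethyl methyl ether, COC(Cl)Cl; water, O
Why: Rieche formylation, an electrophilic aromatic substitution that titanium chelation by the two phenolic oxygens should direct to C-3 between them, the usual site for β-resorcylate esters.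

Step 7
Reactants: 9 benzyl haematommate
Product: 10 benzyl 4-(tert-butoxycarbonyloxy)-3-formyl-2-hydroxy-6-methylbenzoate
Conditions: Boc2O (1.05 equiv), DMAP (5 mol%), CH2Cl2, 0 °C
Reagents that add atoms: di-tert-butyl dicarbonate, CC(C)(C)OC(=O)OC(=O)OC(C)(C)C
Why: DMAP-catalysed carbonate formation should occur at the 4-hydroxyl only, because the 2-hydroxyl is flanked and chelated by the ester and formyl carbonyls.

Step 8
Reactants: 10 benzyl 4-(tert-butoxycarbonyloxy)-3-formyl-2-hydroxy-6-methylbenzoate
Product: 11 4-(tert-butoxycarbonyloxy)-3-formyl-2-hydroxy-6-methylbenzoic acid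
Conditions: H2 (1 atm), Pd/C, EtOAc, rt
Reagents that add atoms: none
Why: Catalytic hydrogenolysis of the benzyl ester is fast at atmospheric pressure, conditions under which a chelated aryl aldehyde and an aryl carbonate are normally left intact.

Step 9
Reactants: 11 4-(tert-butoxycarbonyloxy)-3-formyl-2-hydroxy-6-methylbenzoic acid and 6 racemic 6-(acetoxymethyl)-5,7-dihydroxy-3-methoxyphthalide
Product: 12 racemic 6-(acetoxymethyl)-7-hydroxy-3-methoxy-1-oxo-1,3-dihydroisobenzofuran-5-yl 4-(tert-butoxycarbonyloxy)-3-formyl-2-hydroxy-6-methylbenzoate (the depside)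
Conditions: DCC, CH2Cl2–toluene, 0 °C to rt
Reagents that add atoms: none
Why: Carbodiimide esterification through the O-acylisourea should acylate the C-5 hydroxyl, which is para to the lactone carbonyl, more acidic and less hindered than the peri-chelated C-7 hydroxyl, while the acid's own 2-hydroxyl is chelated and does not self-condense; no amine catalyst is used so that the aryl carbonate is not transferred.

Step 10
Reactants: 12 the racemic depside
Product: 13 racemic galbinic acid methyl acetal 4-O-tert-butyl carbonate (depsidone in which the ring A 2-oxygen is bonded to C-4 of the phthalide)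
Conditions: PhI(OCOCF3)2 (1.1 equiv, slow addition), (CF3)2CHOH–CH2Cl2 (1:1), 2 mM, 0 °C
Reagents that add atoms: none
Why: Ligand exchange of the ring B C-7 hydroxyl on trivalent iodine and departure of iodobenzene give a phenoxonium ion with its positive charge largest at the para carbon C-4; the ring A 2-hydroxyl adds there and deprotonation at C-4 rearomatises ring B. The closest known reaction type is hypervalent-iodine oxidative dearomatisation of a phenol with intramolecular capture by an oxygen nucleophile, the two-electron counterpart of the oxidative depside-to-depsidone cyclisation known with MnO2. The dioxepinone ring forms when the phenolic oxygen adds to the cationic end of the dienyl system, formally a 7-exo-trig closure. No stereocentre is formed and the racemic acetal carbon is not touched. Ring selectivity is secured by the tert-butyl carbonate on the ring A 4-oxygen and by the formyl and ester carbonyls that flank and chelate the ring A 2-hydroxyl, which together leave ring B the more oxidisable phenol; positional selectivity is secured because C-4 is the only C–H of ring B, so that addition at the substituted ortho carbon C-6 cannot rearomatise and reverts. The fluoroalcohol solvent and high dilution keep solvent and a second molecule from capturing the cation.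

Step 11
Reactants: 13 racemic galbinic acid methyl acetal 4-O-tert-butyl carbonate
Product: 14 racemic galbinic acid
Conditions: CF3CO2H–H2O (9:1), rt
Reagents that add atoms: water, O
Why: Acidolysis removes the tert-butyl carbonate (loss of the tert-butyl cation, then decarboxylation) and hydrolyses the pseudo-ester acetal through the phthalidyl oxocarbenium ion, while the primary acetate and the aryl ester lactone tolerate aqueous acid at rt; the lactol centre forms as the racemate.

Step 12
Reactants: 14 racemic galbinic acid
Product: 15 (S)-galbinic acid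
Conditions: acetone–H2O, AcOH (cat.), seed crystals of (S)-15, glass beads, stirred slurry, 25 °C
Reagents that add atoms: none
Why: Proposed new method: in wet, weakly acidic acetone the lactol opens reversibly to the achiral 2-formylbenzoic acid, so the enantiomers interconvert in solution while each crystal keeps its configuration, and in a seeded, abraded slurry of enantiomorphic crystals dissolution of the (R) crystals and growth of the (S) seeds should convert the whole solid into the (S) form, the stereocentre being set by the handedness of the seed; the closest known reaction type is seeded crystallisation-induced asymmetric transformation (attrition-enhanced deracemisation) of racemising conglomerates, together with the crystallisation of mutarotating lactols as single anomers.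

Compound list
1 | atraric acid (methyl 2,4-dihydroxy-3,6-dimethylbenzoate) | COC(=O)c1c(C)cc(O)c(C)c1O | starting material
2 | methyl 3,6-dimethyl-2,4-bis[(2,2,2-trichloroethoxy)carbonyloxy]benzoate | COC(=O)c1c(C)cc(OC(=O)OCC(Cl)(Cl)Cl)c(C)c1OC(=O)OCC(Cl)(Cl)Cl | intermediate
3 | methyl 3-(bromomethyl)-6-(dibromomethyl)-2,4-bis[(2,2,2-trichloroethoxy)carbonyloxy]benzoate | COC(=O)c1c(C(Br)Br)cc(OC(=O)OCC(Cl)(Cl)Cl)c(CBr)c1OC(=O)OCC(Cl)(Cl)Cl | intermediate
4 | racemic 3-acetoxy-6-(acetoxymethyl)-5,7-bis[(2,2,2-trichloroethoxy)carbonyloxy]phthalide | CC(=O)OCc1c(OC(=O)OCC(Cl)(Cl)Cl)cc2c(c1OC(=O)OCC(Cl)(Cl)Cl)C(=O)OC2OC(C)=O | intermediate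
5 | racemic 6-(acetoxymethyl)-3-methoxy-5,7-bis[(2,2,2-trichloroethoxy)carbonyloxy]phthalide | CC(=O)OCc1c(OC(=O)OCC(Cl)(Cl)Cl)cc2c(c1OC(=O)OCC(Cl)(Cl)Cl)C(=O)OC2OC | intermediate
6 | racemic 6-(acetoxymethyl)-5,7-dihydroxy-3-methoxyphthalide | CC(=O)OCc1c(O)cc2c(c1O)C(=O)OC2OC | intermediate
7 | orsellinic acid (2,4-dihydroxy-6-methylbenzoic acid) | Cc1cc(O)cc(O)c1C(=O)O | starting material
8 | benzyl orsellinate | Cc1cc(O)cc(O)c1C(=O)OCc1ccccc1 | intermediate
9 | benzyl haematommate (benzyl 3-formyl-2,4-dihydroxy-6-methylbenzoate) | Cc1cc(O)c(C=O)c(O)c1C(=O)OCc1ccccc1 | intermediate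
10 | benzyl 4-(tert-butoxycarbonyloxy)-3-formyl-2-hydroxy-6-methylbenzoate | Cc1cc(OC(=O)OC(C)(C)C)c(C=O)c(O)c1C(=O)OCc1ccccc1 | intermediate
11 | 4-(tert-butoxycarbonyloxy)-3-formyl-2-hydroxy-6-methylbenzoic acid | Cc1cc(OC(=O)OC(C)(C)C)c(C=O)c(O)c1C(=O)O | intermediate
12 | racemic depside: 6-(acetoxymethyl)-7-hydroxy-3-methoxy-1-oxo-1,3-dihydroisobenzofuran-5-yl 4-(tert-butoxycarbonyloxy)-3-formyl-2-hydroxy-6-methylbenzoate | CC(=O)OCc1c(O)c2c(cc1OC(=O)c1c(C)cc(OC(=O)OC(C)(C)C)c(C=O)c1O)C(OC)OC2=O | intermediate
13 | racemic galbinic acid methyl acetal 4-O-tert-butyl carbonate (depsidone; ring A 2-oxygen bonded to phthalide C-4) | CC(=O)OCc1c(O)c2c(c3c1OC(=O)c1c(C)cc(OC(=O)OC(C)(C)C)c(C=O)c1O3)C(OC)OC2=O | intermediate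
14 | racemic galbinic acid | CC(=O)OCc1c(O)c2c(c3c1OC(=O)c1c(C)cc(O)c(C=O)c1O3)C(O)OC2=O | intermediate
15 | (S)-galbinic acid (S at the lactol carbon) | CC(=O)OCc1c(O)c2c(c3c1OC(=O)c1c(C)cc(O)c(C=O)c1O3)[C@@H](O)OC2=O | target

Total step count: 12
Longest linear sequence: 8 steps (steps 1–4 or 5–8, then 9–12)

Steps most likely to fail

Step 12. The solid may fail to deracemise because the two enantiomers pack together in one crystal form. In that case racemic 14 is resolved by preparative chromatography on an amylose tris(3,5-dimethylphenylcarbamate) stationary phase at −20 °C with an acid-free aprotic eluent, conditions under which ring–chain tautomerism should be slow. The (S) fraction is evaporated cold and precipitated at once to give 15 as the solid. The other fraction, (R)-galbinic acid F1, is left to racemise in wet acetone and returned to 14. This low-temperature enantioseparation of stereolabile compounds is established practice and also supplies the seed crystals for step 12.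

Step 10. Oxidation may attack ring A, over-oxidise ring B to a quinone, or lead to intermolecular coupling. The ether bond is then made by cross-coupling instead of oxidation, setting out from 6 and returning at 13. Diol 6 is iodinated with N-iodosuccinimide in MeCN at C-4, its only ring C–H and the position para to the C-7 hydroxyl, to give racemic 6-(acetoxymethyl)-5,7-dihydroxy-4-iodo-3-methoxyphthalide F2. DCC esterification with acid 11, as in step 9, gives racemic 6-(acetoxymethyl)-7-hydroxy-4-iodo-3-methoxy-1-oxo-1,3-dihydroisobenzofuran-5-yl 4-(tert-butoxycarbonyloxy)-3-formyl-2-hydroxy-6-methylbenzoate F3. Intramolecular Ullmann-type O-arylation (CuI, picolinic acid, K3PO4, DMSO, 60 °C) then joins the ring A 2-oxygen to C-4 and gives 13.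

Step 2. The mono/di differentiation of the two methyl groups may be lost through over- or under-bromination. Each methyl group is then brominated once only and the lactol oxidation level is added after lactonisation, setting out from 2 and returning at 5. Carbonate 2 with NBS (2.1 equiv, AIBN, PhCF3) gives methyl 3,6-bis(bromomethyl)-2,4-bis[(2,2,2-trichloroethoxy)carbonyloxy]benzoate F4. AgOAc in AcOH converts the 3-bromomethyl group into the acetate and closes the lactone from the 6-bromomethyl group and the ester, giving 6-(acetoxymethyl)-5,7-bis[(2,2,2-trichloroethoxy)carbonyloxy]phthalide F5. A second Wohl–Ziegler bromination with one equivalent of NBS should occur at the lactone CH2, whose C–H bonds are held in line with the arene π system while the acetoxymethyl group is shielded by two carbonates; it gives racemic 6-(acetoxymethyl)-3-bromo-5,7-bis[(2,2,2-trichloroethoxy)carbonyloxy]phthalide F6. Methanolysis of this α-bromo ether at rt gives 5.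

Further compounds
F1 | step 12 | (R)-galbinic acid | CC(=O)OCc1c(O)c2c(c3c1OC(=O)c1c(C)cc(O)c(C=O)c1O3)[C@H](O)OC2=O
F2 | step 10 | racemic 6-(acetoxymethyl)-5,7-dihydroxy-4-iodo-3-methoxyphthalide | CC(=O)OCc1c(O)c(I)c2c(c1O)C(=O)OC2OC
F3 | step 10 | racemic 6-(acetoxymethyl)-7-hydroxy-4-iodo-3-methoxy-1-oxo-1,3-dihydroisobenzofuran-5-yl 4-(tert-butoxycarbonyloxy)-3-formyl-2-hydroxy-6-methylbenzoate | CC(=O)OCc1c(O)c2c(c(I)c1OC(=O)c1c(C)cc(OC(=O)OC(C)(C)C)c(C=O)c1O)C(OC)OC2=O
F4 | step 2 | methyl 3,6-bis(bromomethyl)-2,4-bis[(2,2,2-trichloroethoxy)carbonyloxy]benzoate | COC(=O)c1c(CBr)cc(OC(=O)OCC(Cl)(Cl)Cl)c(CBr)c1OC(=O)OCC(Cl)(Cl)Cl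
F5 | step 2 | 6-(acetoxymethyl)-5,7-bis[(2,2,2-trichloroethoxy)carbonyloxy]phthalide | CC(=O)OCc1c(OC(=O)OCC(Cl)(Cl)Cl)cc2c(c1OC(=O)OCC(Cl)(Cl)Cl)C(=O)OC2
F6 | step 2 | racemic 6-(acetoxymethyl)-3-bromo-5,7-bis[(2,2,2-trichloroethoxy)carbonyloxy]phthalide | CC(=O)OCc1c(OC(=O)OCC(Cl)(Cl)Cl)cc2c(c1OC(=O)OCC(Cl)(Cl)Cl)C(=O)OC2Br
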